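**Plan**

1. Numbering: chroman O1, C2, C3, C4, C4a, C5–C8, C8a; ring A is the benzo ring, ring B the C2 aryl, ring C the pyran, ring D the C4 phloroglucinol ring. The target is the 2,4-cis isomer (2S,4S).
2. Retrosynthetic cuts, in order: the five O-protecting groups; the ring D–acyl bond; the C3–H and C4–H bonds (back to a 2H-chromene); O1–C2 together with C2–C3 (ring C); the C4–ring D bond (back to an aryl bromide and a methyl ketone).
3. Enabling feature: C2 with ring B is the carbonyl carbon of a 4-oxygenated benzaldehyde; O1, C8a, C4a, C4 and C3 with rings A and D are a 2-(1-arylvinyl)phenol whose CH2 becomes C3. C4, flanked by rings A and D, carries the charge once the CH2 end has attacked.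
4. Forward: ring D is joined to the ring A ketone at C4 and the carbinol is dehydrated to the diarylethylene. Ring C, the only ring made, closes in the annulation with the ring B aldehyde. Hydrogenation, acylation of ring D with 9-phenylnonanoic acid and one hydrogenolysis follow.
5. Stereochemistry: C2 comes from the chiral confined acid in the annulation; C4 from hydrogen delivery to the chromene face opposite the C2 aryl.
6. Ring B is carried as a benzyl carbonate, not a benzyl ether, so that C2–O1 resists the acidic acylation; it leaves in the final hydrogenolysis.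

Key step: step 5

Assumption: the confined acid is a purchased or separately prepared catalyst, and the antipode that gives the 2S chromene cannot be predicted, so it is fixed by one test run with each antipode.

**Step 1**
Reactants: 1 1,3,5-tris(benzyloxy)benzene
Product: 2 2-bromo-1,3,5-tris(benzyloxy)benzene
Conditions: NBS (1.0 equiv), CH2Cl2, −78 °C to 0 °C, dark
Reagents that add atoms: N-bromosuccinimide, O=C1CCC(=O)N1Br
Why: Electrophilic aromatic bromination with one equivalent of NBS at low temperature should stop at the monobromide, since the three free positions are equivalent and the first bromine lowers the reactivity of the ring; the bromide is made because direct lithiation of aryl benzyl ethers competes with benzylic deprotonation and Wittig rearrangement.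

**Step 2**
Reactants: 2 2-bromo-1,3,5-tris(benzyloxy)benzene; 3 4'-benzyloxy-2'-hydroxyacetophenone
Product: 7 rac-5-(benzyloxy)-2-{1-hydroxy-1-[2,4,6-tris(benzyloxy)phenyl]ethyl}phenol, via 2,4,6-tris(benzyloxy)phenyllithium 4 (not isolated), via dichloro[2,4,6-tris(benzyloxy)phenyl]cerium 5 (not isolated), via lithium 2-acetyl-5-(benzyloxy)phenoxide 6 (not isolated)
Conditions: 2, n-BuLi, THF, −78 °C; anhydrous CeCl3, −78 °C; then 3 pre-treated with LiN(SiMe3)2 (1.0 equiv) in THF, −78 °C to 0 °C; aq. NH4Cl
Reagents that add atoms: none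
Why: Bromine–lithium exchange at −78 °C outruns benzylic deprotonation, and transmetalation to cerium gives a nucleophile of low basicity that should add to the methyl ketone of the lithium phenoxide (organocerium 1,2-addition to an enolisable ketone) instead of enolising it; the carbinol carbon forms racemic and is removed in step 3.

**Step 3**
Reactants: 7 rac-5-(benzyloxy)-2-{1-hydroxy-1-[2,4,6-tris(benzyloxy)phenyl]ethyl}phenol
Product: 8 5-(benzyloxy)-2-{1-[2,4,6-tris(benzyloxy)phenyl]vinyl}phenol
Conditions: PPTS (cat.), 4 Å MS, toluene, 40 °C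
Reagents that add atoms: none
Why: Acid-catalysed E1 dehydration: the tertiary, doubly benzylic alcohol ionises under a weak buffered acid because the cation is stabilised by ring D and the ortho-hydroxyaryl ring, and loss of a methyl proton should give the 1,1-diarylethylene without touching the benzyl ethers.

**Step 4**
Reactants: 9 4-hydroxybenzaldehyde
Product: 10 benzyl 4-formylphenyl carbonate
Conditions: CbzCl, Et3N, DMAP (cat.), CH2Cl2, 0 °C to rt
Reagents that add atoms: benzyl chloroformate, O=C(Cl)OCc1ccccc1
Why: O-acylation of the phenol with a chloroformate under amine base gives the aryl benzyl carbonate, which makes the ring B oxygen a weak donor (a more electrophilic aldehyde now, an acid-stable C2–O1 benzylic ether later) and is removed by the same hydrogenolysis as the benzyl ethers.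

**Step 5**
Reactants: 8 5-(benzyloxy)-2-{1-[2,4,6-tris(benzyloxy)phenyl]vinyl}phenol; 10 benzyl 4-formylphenyl carbonate
Product: 12 benzyl 4-{(2S)-7-(benzyloxy)-4-[2,4,6-tris(benzyloxy)phenyl]-2H-chromen-2-yl}phenyl carbonate, via aryloxycarbenium ion 11 (not isolated)
Conditions: chiral confined imidodiphosphorimidate acid (IDPi, 5 mol %, the enantiomer that gives (2S)-12), 5 Å MS, CHCl3–cyclohexane, −40 °C, dark; Et3N quench at −40 °C; product used at once
Reagents that add atoms: none
Why: Proposed new method: the acid activates aldehyde 10, phenol 8 adds and water is lost to the sieves, which gives aryloxycarbenium ion 11 as a contact ion pair inside the chiral anion; the CH2 terminus of the alkene then attacks the carbenium carbon (O1–C2 already in place, C2–C3 formed) in a 6-endo-trig closure of ring C, and the resulting C4 cation, stabilised by rings A and D, loses a C3 proton to the anion to give the 2H-chromene and return the acid. The closest known reaction types are the acid-promoted condensation of 2-alkenylphenols with aldehydes to racemic 2H-chromenes and the asymmetric Prins cyclisations and oxa-Pictet–Spengler reactions run through oxocarbenium ions under confined imidodiphosphorimidate acids. C2 is the only new stereocentre and is controlled by the catalyst, whose anion shields one face of the oxocarbenium carbon. The step needs regioselectivity (6-endo attack through CH2, not 5-exo through the internal carbon, and no Friedel–Crafts attack by ring D), which the 1,1-diaryl substitution secures by making the CH2 end the only site whose attack leaves a doubly benzylic cation, and by the closure being intramolecular. A stepwise course, in which the alkene first attacks the protonated aldehyde and the phenol then closes on the allylic cation, would form the same two bonds, and low temperature, darkness and the cold amine quench are meant to keep the product's C2–O1 bond from ionising.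

**Step 6**
Reactants: 12 benzyl 4-{(2S)-7-(benzyloxy)-4-[2,4,6-tris(benzyloxy)phenyl]-2H-chromen-2-yl}phenyl carbonate
Product: 13 benzyl 4-{(2S,4S)-7-(benzyloxy)-4-[2,4,6-tris(benzyloxy)phenyl]chroman-2-yl}phenyl carbonate
Conditions: [Ir(cod)(PCy3)(py)]PF6 (5 mol %), H2 (50 bar), CH2Cl2, rt, dark
Reagents that add atoms: none
Why: Homogeneous alkene hydrogenation with the cationic iridium catalyst reduces hindered trisubstituted styrenes without cleaving aryl benzyl ethers or the benzyl carbonate, and hydrogen should be delivered to the C3=C4 face opposite the C2 aryl group, which places the C4 hydrogen trans to ring B and ring D cis to it (4S).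

**Step 7**
Reactants: 13 benzyl 4-{(2S,4S)-7-(benzyloxy)-4-[2,4,6-tris(benzyloxy)phenyl]chroman-2-yl}phenyl carbonate; 14 9-phenylnonanoic acid
Product: 16 benzyl 4-{(2S,4S)-7-(benzyloxy)-4-[2,4,6-tris(benzyloxy)-3-(9-phenylnonanoyl)phenyl]chroman-2-yl}phenyl carbonate, via 9-phenylnonanoic trifluoroacetic anhydride 15 (not isolated)
Conditions: 14, (CF3CO)2O, CH2Cl2, 0 °C, 30 min; then 13, 0 °C to rt
Reagents that add atoms: none
Why: Friedel–Crafts acylation by the mixed trifluoroacetic anhydride: each free position of ring D lies ortho, ortho and para to three benzyloxy groups and should react well ahead of C6 of ring A (two oxygen donors) and of the carbonate-deactivated ring B, the two free positions of ring D give the same product, and C2 and C4 stay untouched because the electron-poor ring B keeps C2–O1 from ionising in CF3CO2H.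

**Step 8**
Reactants: 16 benzyl 4-{(2S,4S)-7-(benzyloxy)-4-[2,4,6-tris(benzyloxy)-3-(9-phenylnonanoyl)phenyl]chroman-2-yl}phenyl carbonate
Product: 17 1-{2,4,6-trihydroxy-3-[(2S,4S)-7-hydroxy-2-(4-hydroxyphenyl)chroman-4-yl]phenyl}-9-phenylnonan-1-one
Conditions: H2 (1 atm), 10% Pd/C, EtOAc–MeOH, rt
Reagents that add atoms: none
Why: Hydrogenolysis over palladium cleaves the four aryl benzyl ethers and the benzyl carbonate (which then loses CO2), while the hydrogen-bonded acylphloroglucinol ketone, the chroman C2–O1 bond and both stereocentres should survive the mild conditions.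

**Compound list**

1 | 1,3,5-tris(benzyloxy)benzene | C(c1ccccc1)Oc1cc(OCc2ccccc2)cc(OCc2ccccc2)c1 | starting material
2 | 2-bromo-1,3,5-tris(benzyloxy)benzene | Brc1c(OCc2ccccc2)cc(OCc2ccccc2)cc1OCc1ccccc1 | intermediate
3 | 4'-benzyloxy-2'-hydroxyacetophenone | CC(=O)c1ccc(OCc2ccccc2)cc1O | starting material
4 | 2,4,6-tris(benzyloxy)phenyllithium (not isolated) | [Li]c1c(OCc2ccccc2)cc(OCc2ccccc2)cc1OCc1ccccc1 | intermediate
5 | dichloro[2,4,6-tris(benzyloxy)phenyl]cerium (not isolated) | Cl[Ce](Cl)c1c(OCc2ccccc2)cc(OCc2ccccc2)cc1OCc1ccccc1 | intermediate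
6 | lithium 2-acetyl-5-(benzyloxy)phenoxide (not isolated) | CC(=O)c1ccc(OCc2ccccc2)cc1[O-].[Li+] | intermediate
7 | rac-5-(benzyloxy)-2-{1-hydroxy-1-[2,4,6-tris(benzyloxy)phenyl]ethyl}phenol | CC(O)(c1ccc(OCc2ccccc2)cc1O)c1c(OCc2ccccc2)cc(OCc2ccccc2)cc1OCc1ccccc1 | intermediate
8 | 5-(benzyloxy)-2-{1-[2,4,6-tris(benzyloxy)phenyl]vinyl}phenol | C=C(c1ccc(OCc2ccccc2)cc1O)c1c(OCc2ccccc2)cc(OCc2ccccc2)cc1OCc1ccccc1 | intermediate
9 | 4-hydroxybenzaldehyde | O=Cc1ccc(O)cc1 | starting material
10 | benzyl 4-formylphenyl carbonate | O=Cc1ccc(OC(=O)OCc2ccccc2)cc1 | intermediate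
11 | aryloxycarbenium ion from 8 and 10, cation of the ion pair with the catalyst anion (not isolated) | C=C(c1ccc(OCc2ccccc2)cc1[O+]=Cc1ccc(OC(=O)OCc2ccccc2)cc1)c1c(OCc2ccccc2)cc(OCc2ccccc2)cc1OCc1ccccc1 | intermediate
12 | benzyl 4-{(2S)-7-(benzyloxy)-4-[2,4,6-tris(benzyloxy)phenyl]-2H-chromen-2-yl}phenyl carbonate | C(c1ccccc1)Oc1cc(OCc2ccccc2)c(C2=C[C@@H](c3ccc(OC(=O)OCc4ccccc4)cc3)Oc3cc(OCc4ccccc4)ccc32)c(OCc2ccccc2)c1 | intermediate
13 | benzyl 4-{(2S,4S)-7-(benzyloxy)-4-[2,4,6-tris(benzyloxy)phenyl]chroman-2-yl}phenyl carbonate (2,4-cis) | C(c1ccccc1)Oc1cc(OCc2ccccc2)c([C@H]2C[C@@H](c3ccc(OC(=O)OCc4ccccc4)cc3)Oc3cc(OCc4ccccc4)ccc32)c(OCc2ccccc2)c1 | intermediate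
14 | 9-phenylnonanoic acid | O=C(O)CCCCCCCCc1ccccc1 | starting material
15 | 9-phenylnonanoic trifluoroacetic anhydride (not isolated) | O=C(CCCCCCCCc1ccccc1)OC(=O)C(F)(F)F | intermediate
16 | benzyl 4-{(2S,4S)-7-(benzyloxy)-4-[2,4,6-tris(benzyloxy)-3-(9-phenylnonanoyl)phenyl]chroman-2-yl}phenyl carbonate | O=C(CCCCCCCCc1ccccc1)c1c(OCc2ccccc2)cc(OCc2ccccc2)c([C@H]2C[C@@H](c3ccc(OC(=O)OCc4ccccc4)cc3)Oc3cc(OCc4ccccc4)ccc32)c1OCc1ccccc1 | intermediate
17 | 1-{2,4,6-trihydroxy-3-[(2S,4S)-7-hydroxy-2-(4-hydroxyphenyl)chroman-4-yl]phenyl}-9-phenylnonan-1-one | O=C(CCCCCCCCc1ccccc1)c1c(O)cc(O)c([C@H]2C[C@@H](c3ccc(O)cc3)Oc3cc(O)ccc32)c1O | target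

**Count and risks**

Total step count: 8. Longest linear sequence: 7 steps (steps 1, 2, 3, 5, 6, 7, 8, from 1); step 4 is a one-step side branch.

Steps most likely to fail:

Step 5 (annulation). What may go wrong: weak discrimination between the two faces of the oxocarbenium carbon, loss of the C2 configuration through acid-induced ionisation of the product's C2–O1 bond, or attack of ring D instead of the alkene on the activated aldehyde. The fallback uses known reactions only: C2 is set by an asymmetric conjugate addition and the C4–ring D bond by carbonyl addition. It sets out from 3 and 2 and returns at 12. Heating 3 with N,N-dimethylformamide dimethyl acetal should give the enaminone (E)-1-[4-(benzyloxy)-2-hydroxyphenyl]-3-(dimethylamino)prop-2-en-1-one F1, which aqueous HCl in CH2Cl2 closes to 7-(benzyloxy)-4H-chromen-4-one F2. 4-Hydroxyphenylboronic acid and benzyl chloroformate (pyridine, CH2Cl2) give [4-(benzyloxycarbonyloxy)phenyl]boronic acid F3. Conjugate addition of F3 to F2 with Pd(OCOCF3)2, the antipode of the tert-butyl pyridine–oxazoline ligand that leads to 2S, NH4PF6 and water in ClCH2CH2Cl at 60 °C should give the flavanone benzyl 4-[(2S)-7-(benzyloxy)-4-oxochroman-2-yl]phenyl carbonate F4. Organocerium 5, made from 2 as in step 2, is added to the ketone of F4 at −78 °C to give the tertiary alcohol benzyl 4-{(2S)-7-(benzyloxy)-4-hydroxy-4-[2,4,6-tris(benzyloxy)phenyl]chroman-2-yl}phenyl carbonate F5 as both C4 epimers, and PPTS in toluene removes water to give 12.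

Step 6 (hydrogenation). What may go wrong: stalled reduction because the two ortho benzyloxy groups of ring D shield both faces of C4, too small a preference for delivery opposite the C2 aryl, or opening of the chromene by traces of acid from the iridium hydride before it is reduced. The fallback is an ionic hydrogenation of 12 with Et3SiH and CF3CO2H in CH2Cl2 at −40 °C: protonation at C3 gives the C4 cation stabilised by rings A and D, and hydride from the silane should enter pseudo-axially, opposite the C2 aryl, to give the same cis chroman. It sets out from 12 and returns at 13; no new isolable compound lies on this path (F0).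

Step 7 (acylation). What may go wrong: acylation at C6 of ring A in competition with ring D, trifluoroacetylation of ring D, or acid-induced opening of ring C. The fallback builds the ketone in three known operations with a weaker electrophile under non-protic conditions; it sets out from 13 and returns at 16. Vilsmeier–Haack formylation of 13 (POCl3, DMF, 0 °C to rt) should give, selectively on the most electron-rich ring, the iminium salt {2,4,6-tris(benzyloxy)-3-[(2S,4S)-7-(benzyloxy)-2-(4-{[(benzyloxy)carbonyl]oxy}phenyl)chroman-4-yl]benzylidene}dimethylammonium chloride F6, which aqueous NaOAc hydrolyses to the aldehyde benzyl 4-{(2S,4S)-7-(benzyloxy)-4-[2,4,6-tris(benzyloxy)-3-formylphenyl]chroman-2-yl}phenyl carbonate F7. (8-Phenyloctyl)magnesium bromide in THF at −78 °C, where the aldehyde reacts before the aryl carbonate, gives the secondary alcohol benzyl 4-{(2S,4S)-7-(benzyloxy)-4-[2,4,6-tris(benzyloxy)-3-(1-hydroxy-9-phenylnonyl)phenyl]chroman-2-yl}phenyl carbonate F8 as a mixture of carbinol epimers, and Dess–Martin oxidation gives 16.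

**Further compounds**

F1 | step 5 | (E)-1-[4-(benzyloxy)-2-hydroxyphenyl]-3-(dimethylamino)prop-2-en-1-one | CN(C)/C=C/C(=O)c1ccc(OCc2ccccc2)cc1O
F2 | step 5 | 7-(benzyloxy)-4H-chromen-4-one | O=c1ccoc2cc(OCc3ccccc3)ccc12
F3 | step 5 | [4-(benzyloxycarbonyloxy)phenyl]boronic acid | OB(O)c1ccc(OC(=O)OCc2ccccc2)cc1
F4 | step 5 | benzyl 4-[(2S)-7-(benzyloxy)-4-oxochroman-2-yl]phenyl carbonate | O=C1C[C@@H](c2ccc(OC(=O)OCc3ccccc3)cc2)Oc2cc(OCc3ccccc3)ccc21
F5 | step 5 | benzyl 4-{(2S)-7-(benzyloxy)-4-hydroxy-4-[2,4,6-tris(benzyloxy)phenyl]chroman-2-yl}phenyl carbonate (C4 epimers) | OC1(c2c(OCc3ccccc3)cc(OCc3ccccc3)cc2OCc2ccccc2)C[C@@H](c2ccc(OC(=O)OCc3ccccc3)cc2)Oc2cc(OCc3ccccc3)ccc21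
F0 | step 6 | none | none
F6 | step 7 | {2,4,6-tris(benzyloxy)-3-[(2S,4S)-7-(benzyloxy)-2-(4-{[(benzyloxy)carbonyl]oxy}phenyl)chroman-4-yl]benzylidene}dimethylammonium chloride | C[N+](C)=Cc1c(OCc2ccccc2)cc(OCc2ccccc2)c([C@H]2C[C@@H](c3ccc(OC(=O)OCc4ccccc4)cc3)Oc3cc(OCc4ccccc4)ccc32)c1OCc1ccccc1.[Cl-]
F7 | step 7 | benzyl 4-{(2S,4S)-7-(benzyloxy)-4-[2,4,6-tris(benzyloxy)-3-formylphenyl]chroman-2-yl}phenyl carbonate | O=Cc1c(OCc2ccccc2)cc(OCc2ccccc2)c([C@H]2C[C@@H](c3ccc(OC(=O)OCc4ccccc4)cc3)Oc3cc(OCc4ccccc4)ccc32)c1OCc1ccccc1
F8 | step 7 | benzyl 4-{(2S,4S)-7-(benzyloxy)-4-[2,4,6-tris(benzyloxy)-3-(1-hydroxy-9-phenylnonyl)phenyl]chroman-2-yl}phenyl carbonate (carbinol epimers) | OC(CCCCCCCCc1ccccc1)c1c(OCc2ccccc2)cc(OCc2ccccc2)c([C@H]2C[C@@H](c3ccc(OC(=O)OCc4ccccc4)cc3)Oc3cc(OCc4ccccc4)ccc32)c1OCc1ccccc1
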